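The earlier runs and the new flask are calculated for an exercise; scatter was added.

The pitfall here is to take D/G for a constant of the recipe, as one fitted number would, when the grey and violet runs, with the same Q and E, climb through the whole span of their readings.

| flask | Q | E | L | remark | time |
|---|---|---|---|---|---|
| grey | 1 M | 1.2 M | 12 mM | run made earlier |  |
| violet | 1 M | 1.2 M | 50 mM | run made earlier |  |
| flask | 1.0 M | 1.20 M | 25 mM |  | 30 min |

| run | time / min | D / % | G / % |
|---|---|---|---|
| grey | 1.50 | 16.4 | 34.6 |
| grey | 5.00 | 26.8 | 49.8 |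
| grey | 8.00 | 30.1 | 52.7 |
| grey | 12.0 | 32.6 | 53.8 |
| grey | 20.0 | 34.8 | 51.8 |
| grey | 25.0 | 35.8 | 51.5 |
| grey | 30.0 | 38.1 | 50.6 |
| violet | 4.00 | 32.2 | 40.0 |
| violet | 8.00 | 40.0 | 42.8 |
| violet | 12.0 | 44.0 | 43.3 |
| violet | 15.0 | 44.7 | 40.3 |
| violet | 20.0 | 48.8 | 38.6 |
| violet | 25.0 | 50.4 | 36.1 |
| violet | 30.0 | 52.1 | 35.2 |

(each reading ± 0.5 percentage points)

- ratio of D to G at 2.0 s
- ratio of D to G at 1.0 min
- ratio of D to G at 30 min

My first question is whether L has had time to act by 2.0 s: that moment is hardly any of the span to the earliest grey reading, so I expect the ratio there at or below that reading's 0.474, which I take as my early value.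

The next question is what the charged [L] does later. At 30.0 min the grey run reads 0.753 and the violet run 1.48, so from grey to violet the excess over the early value, 0.279 and 1.01, grows by a factor of 3.62 while the charged [L] grows by a factor of 4.17. These readings make 0.899 the apparent order in L of the excess, the power of the charged [L] by which D/G climbs above its early value at a fixed time and fixed charges of Q and E.

The new flask, charged with 25 mM of L, lies between the two runs in that charge, so I reckon its excess at 0.540 and commit to a D/G of 1.01 at 30 min. The forecast, working from an early value of 0.44 and “interpolating the excess over 0.44 between runs”, gives 0.44, 0.48 and 1.03 at the three times, the last against my 1.01.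

The new flask gives 0.389, 0.484 and 1.03.

    Q + E ⇌ G (K = 6.00 L mol⁻¹, k = 0.00700 L mol⁻¹ s⁻¹)
    Q + E ⇌ D (K = 38.0 L mol⁻¹, k = 0.00270 L mol⁻¹ s⁻¹)
    G + L ⇌ D + L, rate k3*[L]*[G] forward; the back reaction follows from the equilibrium constant (k = 0.0750 L mol⁻¹ s⁻¹)
    Q + L → Z (k = 8.10 × 10⁻⁴ L mol⁻¹ s⁻¹)
    X ⇌ G, rate k5*(cs5 - [G]) while solid is left; crystals form when [G] > cs5 (solubility = 0.100 M, k = 0.0190 s⁻¹)
    Q + G → J (k = 0.00120 L mol⁻¹ s⁻¹)

So the forecast held within its margins. At 30.0 min the new flask still has 83.0% of its charge as L, and the neighbour flask with 0.015 M of L has 83.0% of its own. Measured from my early value, the excess of the new flask is 0.556, against the 0.540 that the order gave. Put to use on that neighbour, the same order gives 0.815 at 30 min, and the neighbour stands at 0.827.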